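**Retrosynthetic overview**

1. The butylidene butenolide is made last, by AgNO3-catalysed 5-exo-dig lactonisation of the (Z)-2-en-4-ynoic acid 27; the alkyne comes from Sonogashira coupling of pent-1-yne with the C3 enol triflate, the acid from the C2 methyl ester.
2. The phthalide comes before that: convex-face addition of 2-(methoxycarbonyl)phenylmagnesium chloride to the C8 cyclobutanone 19, then lactonisation, fixes the spiro carbon C8.
3. The strategy rests on the cyclobutane (C1, C6, C7, C8) cis-fused to the cyclohexene (C1–C6). Its ring-fusion bond C1–C6 and the bond from the spiro carbon C8 to the CH–propyl carbon C7 are made together by an auxiliary-controlled intramolecular [2+2] of a keteniminium (C1=C8, C8 as latent C=O) with the Z alkene C6=C7, tethered through C2=C3–C4–C5 (15 → 19).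
4. Amide 15 comes from butanal and the C4 phosphonium salt (Z-selective Wittig), Masamune–Brooks homologation, alkylation with the bromoacetamide of (2S,5S)-2,5-dimethylpyrrolidine and Z-selective enol triflation.
5. Ring order: cyclohexene and cyclobutane together (step 6), phthalide lactone (step 7), butenolide (step 10).

Key step: step 6

Numbering: the carbocyclic core is numbered as bicyclo[4.2.0]oct-2-ene throughout (C1 ring-fusion CH next to C8; C2=C3 alkene with the ester or lactone carbonyl on C2; C6 second ring-fusion CH; C7 CH–propyl; C8 ketone, later spiro carbon).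

Assumption: the (2S,5S)-auxiliary is taken to give the (1R,6S,7R) cycloadduct; the sense of induction must be checked on 19, and if it is opposite, (2R,5R)-2,5-dimethylpyrrolidine is used in step 3 with nothing else changed.

**Route**

Step 1
Reactants: 1 butanal; 2 (3-carboxypropyl)triphenylphosphonium bromide
Product: 4 (Z)-oct-4-enoic acid, via phosphonium ylide 3 (not isolated)
Conditions: 2, NaN(SiMe3)2 (2.1 equiv), THF, 0 °C; then 1, −78 °C → rt; 1 M HCl
Reagents that add atoms: none
Why: Wittig reaction of a non-stabilised ylide with an aliphatic aldehyde under lithium-free conditions runs through the kinetically favoured cis-oxaphosphetane and should give the Z alkene.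

Step 2
Reactants: 4 (Z)-oct-4-enoic acid; 5 potassium methyl malonate
Product: 8 methyl (Z)-3-oxodec-6-enoate, via acyl imidazolide 6 (not isolated), via acylmalonate half-ester 7 (not isolated)
Conditions: 1,1'-carbonyldiimidazole, THF, rt; then 5, MgCl2, Et3N, THF, rt → 40 °C; 1 M HCl
Reagents that add atoms: none
Why: Masamune–Brooks homologation, in which the acyl imidazolide C-acylates the magnesium enolate of the malonate half-ester and the adduct loses CO2, under conditions that leave the Z alkene untouched.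

Step 3
Reactants: 9 (2S,5S)-2,5-dimethylpyrrolidine; 10 bromoacetyl bromide
Product: 11 2-bromo-1-[(2S,5S)-2,5-dimethylpyrrolidin-1-yl]ethan-1-one
Conditions: aq. K2CO3, CH2Cl2, 0 °C
Reagents that add atoms: none
Why: Schotten–Baumann N-acylation of the secondary amine by the acid bromide is far faster than displacement of the primary bromide, and the stereocentres of the auxiliary are not involved.

Step 4
Reactants: 8 methyl (Z)-3-oxodec-6-enoate; 11 2-bromo-1-[(2S,5S)-2,5-dimethylpyrrolidin-1-yl]ethan-1-one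
Product: 13 methyl (6Z)-2-{2-[(2S,5S)-2,5-dimethylpyrrolidin-1-yl]-2-oxoethyl}-3-oxodec-6-enoate (C2 epimers), via sodium enolate 12 (not isolated)
Conditions: NaH, THF, 0 °C; then 11, 0 °C → rt
Reagents that add atoms: none
Why: SN2 C-alkylation of the soft β-keto ester enolate by the reactive α-bromoamide; the new C2 centre forms as a mixture and becomes sp2 again in step 5.

Step 5
Reactants: 13 methyl (6Z)-2-{2-[(2S,5S)-2,5-dimethylpyrrolidin-1-yl]-2-oxoethyl}-3-oxodec-6-enoate
Product: 15 methyl (2Z,6Z)-2-{2-[(2S,5S)-2,5-dimethylpyrrolidin-1-yl]-2-oxoethyl}-3-(trifluoromethylsulfonyloxy)deca-2,6-dienoate, via chelated sodium enolate 14 (not isolated)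
Conditions: NaH, THF, 0 °C; PhNTf2, 0 °C → rt; dilute HCl work-up
Reagents that add atoms: N-phenylbis(trifluoromethanesulfonimide), O=S(=O)(N(c1ccccc1)S(=O)(=O)C(F)(F)F)C(F)(F)F
Why: The sodium enolate is chelated between the enolate and ester oxygens, so O-sulfonylation with the triflimide (which, unlike Tf2O, does not activate the tertiary amide) should give the 2Z enol triflate with ester and OTf cis, which places the amide arm and the alkenyl chain cis as the cycloaddition requires.

Step 6
Reactants: 15 methyl (2Z,6Z)-2-{2-[(2S,5S)-2,5-dimethylpyrrolidin-1-yl]-2-oxoethyl}-3-(trifluoromethylsulfonyloxy)deca-2,6-dienoate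
Product: 19 methyl (1R,6S,7R)-8-oxo-7-propyl-3-(trifluoromethylsulfonyloxy)bicyclo[4.2.0]oct-2-ene-2-carboxylate, via O-triflyliminium triflate 16 (not isolated), via keteniminium triflate 17 (not isolated), via cyclobutaniminium triflate 18 (not isolated)
Conditions: Tf2O, 2,6-di-tert-butyl-4-methylpyridine, (CH2Cl)2, −20 °C → 60 °C; then aq. NaHCO3, rt
Reagents that add atoms: water, O
Why: Proposed new method: Tf2O O-sulfonylates the tertiary amide (16), the hindered pyridine removes the α-proton (also allylic to C2=C3) and triflate leaves to give vinylketeniminium 17, whose electrophilic central carbon C8 is attacked by C7 of the tethered Z alkene while the enamine-like α-carbon C1 bonds to C6 in an asynchronous thermal [2+2], and the cyclobutaniminium 18 is then hydrolysed to the ketone. The closest known reaction type is the intramolecular keteniminium–alkene [2+2] of ω-alkenyl amides to bicyclo[n.2.0]alkanones, also run with 2,5-dimethylpyrrolidine amides; what has not been shown is a keteniminium conjugated to an ester- and triflate-bearing alkene through which the tether runs. The cyclohexene closes in the fused mode through the C1–C6 bond (all four tether atoms C2–C5 inside the new six-membered ring) and the cyclobutane closes through the C8–C7 bond onto the same alkene, whereas the bridged bicyclo[4.1.1] mode (C8–C6 and C1–C7) is out of reach because the Z C2=C3 bond holds C1 and C4 cis and the tether is short. C6 and C7 take their relative configuration from the Z alkene by suprafacial addition (H6 and H7 cis, propyl endo), C1 follows from the obligatory cis 4/6 ring fusion, and the absolute sense (1R,6S,7R) is set by the C2-symmetric (2S,5S)-2,5-dimethylpyrrolidinium unit, whose methyl groups block one of the two approach paths of the alkene to C8. The step needs fused regiochemistry, transfer of the alkene geometry and one enantioface, which the tether, the near-concerted ring closure and the auxiliary should secure, and it needs the [2+2] to outrun capture of C8 by the C2 ester carbonyl and enamine-mediated epimerisation at C7, which the non-nucleophilic base and the mild bicarbonate hydrolysis should favour.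

Step 7
Reactants: 19 methyl (1R,6S,7R)-8-oxo-7-propyl-3-(trifluoromethylsulfonyloxy)bicyclo[4.2.0]oct-2-ene-2-carboxylate; 20 methyl 2-iodobenzoate
Product: 23 methyl (1R,6S,7R,8R)-3'-oxo-7-propyl-3-(trifluoromethylsulfonyloxy)-3'H-spiro[bicyclo[4.2.0]oct-2-ene-8,1'-[2]benzofuran]-2-carboxylate, via arylmagnesium chloride 21 (not isolated), via chloromagnesium alkoxide 22 (not isolated)
Conditions: 20, iPrMgCl·LiCl, THF, −40 °C; then 19, −78 °C → rt; aq. NH4Cl
Reagents that add atoms: none
Why: Iodine–magnesium exchange gives the ester-bearing arylmagnesium, which should undergo 1,2-addition to the strained cyclobutanone from the convex face (that of H1 and H7, opposite the C1–C2 bond and the endo propyl group), setting C8 as R, after which the alkoxide closes the phthalide by acyl substitution on the neighbouring methyl ester.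

Step 8
Reactants: 23 methyl (1R,6S,7R,8R)-3'-oxo-7-propyl-3-(trifluoromethylsulfonyloxy)-3'H-spiro[bicyclo[4.2.0]oct-2-ene-8,1'-[2]benzofuran]-2-carboxylate; 24 pent-1-yne
Product: 25 methyl (1R,6S,7R,8R)-3'-oxo-3-(pent-1-yn-1-yl)-7-propyl-3'H-spiro[bicyclo[4.2.0]oct-2-ene-8,1'-[2]benzofuran]-2-carboxylate
Conditions: Pd(PPh3)2Cl2 (5 mol %), CuI (10 mol %), Et3N, THF, rt
Reagents that add atoms: none
Why: Sonogashira coupling, in which oxidative addition of zerovalent palladium into the electron-poor enol triflate is easy at room temperature and neither the lactone nor any stereocentre is touched.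

Step 9
Reactants: 25 methyl (1R,6S,7R,8R)-3'-oxo-3-(pent-1-yn-1-yl)-7-propyl-3'H-spiro[bicyclo[4.2.0]oct-2-ene-8,1'-[2]benzofuran]-2-carboxylate
Product: 27 (1R,6S,7R,8R)-3'-oxo-3-(pent-1-yn-1-yl)-7-propyl-3'H-spiro[bicyclo[4.2.0]oct-2-ene-8,1'-[2]benzofuran]-2-carboxylic acid, via dilithium hydroxy dicarboxylate 26 (not isolated)
Conditions: LiOH, THF/MeOH/H2O, 40 °C; then 1 M HCl to pH 2, rt
Reagents that add atoms: lithium hydroxide, [Li+].[OH-]
Why: Saponification cleaves the methyl enoate and opens the phthalide to its carboxylate, and on acidification the tertiary γ-hydroxy acid should relactonise spontaneously without breaking the C8–O bond, so no stereocentre is affected.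

Step 10
Reactants: 27 (1R,6S,7R,8R)-3'-oxo-3-(pent-1-yn-1-yl)-7-propyl-3'H-spiro[bicyclo[4.2.0]oct-2-ene-8,1'-[2]benzofuran]-2-carboxylic acid
Product: 28 CNP0248594.2, the (1R,6S,7R,8R) spirophthalide carrying the (Z)-butylidene butenolide fused at C2–C3
Conditions: AgNO3 (10 mol %), acetone, rt, dark
Reagents that add atoms: none
Why: Silver-catalysed cycloisomerisation of a (Z)-2-en-4-ynoic acid, in which anti attack of the carboxyl oxygen on the silver-activated proximal alkyne carbon (5-exo-dig) and protodemetalation place the propyl chain cis to the ring oxygen and should give the Z butylidene butenolide.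

**Compound list**

1 | butanal | CCCC=O | starting material
2 | (3-carboxypropyl)triphenylphosphonium bromide | OC(=O)CCC[P+](c1ccccc1)(c1ccccc1)c1ccccc1.[Br-] | starting material
3 | sodium 4-(triphenylphosphoranylidene)butanoate (ylide) | [Na+].[O-]C(=O)CCC=P(c1ccccc1)(c1ccccc1)c1ccccc1 | intermediate
4 | (Z)-oct-4-enoic acid | CCC/C=C\CCC(=O)O | intermediate
5 | potassium methyl malonate (potassium 3-methoxy-3-oxopropanoate) | COC(=O)CC(=O)[O-].[K+] | starting material
6 | (Z)-1-(imidazol-1-yl)oct-4-en-1-one | CCC/C=C\CCC(=O)n1ccnc1 | intermediate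
7 | (Z)-2-(methoxycarbonyl)-3-oxodec-6-enoic acid (magnesium salt in the flask; drawn as the free acid) | CCC/C=C\CCC(=O)C(C(=O)O)C(=O)OC | intermediate
8 | methyl (Z)-3-oxodec-6-enoate | CCC/C=C\CCC(=O)CC(=O)OC | intermediate
9 | (2S,5S)-2,5-dimethylpyrrolidine | N1[C@@H](C)CC[C@@H]1C | starting material
10 | bromoacetyl bromide | O=C(Br)CBr | starting material
11 | 2-bromo-1-[(2S,5S)-2,5-dimethylpyrrolidin-1-yl]ethan-1-one | BrCC(=O)N1[C@@H](C)CC[C@@H]1C | intermediate
12 | sodium (2Z,6Z)-1-methoxy-1-oxodeca-2,6-dien-3-olate (enolate of 8) | [Na+].CCC/C=C\CC/C([O-])=C/C(=O)OC | intermediate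
13 | methyl (6Z)-2-{2-[(2S,5S)-2,5-dimethylpyrrolidin-1-yl]-2-oxoethyl}-3-oxodec-6-enoate (C2 epimers) | CCC/C=C\CCC(=O)C(CC(=O)N1[C@@H](C)CC[C@@H]1C)C(=O)OC | intermediate
14 | sodium (2Z,6Z)-enolate of 13 (enolate oxygen cis to the ester) | [Na+].COC(=O)/C(CC(=O)N1[C@@H](C)CC[C@@H]1C)=C(/CC/C=C\CCC)[O-] | intermediate
15 | methyl (2Z,6Z)-2-{2-[(2S,5S)-2,5-dimethylpyrrolidin-1-yl]-2-oxoethyl}-3-(trifluoromethylsulfonyloxy)deca-2,6-dienoate | COC(=O)/C(CC(=O)N1[C@@H](C)CC[C@@H]1C)=C(/CC/C=C\CCC)OS(=O)(=O)C(F)(F)F | intermediate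
16 | O-triflyliminium triflate of 15 (amide C=O converted into C(OTf)=N+) | COC(=O)/C(CC(OS(=O)(=O)C(F)(F)F)=[N+]1[C@@H](C)CC[C@@H]1C)=C(/CC/C=C\CCC)OS(=O)(=O)C(F)(F)F.[O-]S(=O)(=O)C(F)(F)F | intermediate
17 | keteniminium triflate (CH=C=N+ on C2 of the Z enol triflate) | COC(=O)/C(C=C=[N+]1[C@@H](C)CC[C@@H]1C)=C(/CC/C=C\CCC)OS(=O)(=O)C(F)(F)F.[O-]S(=O)(=O)C(F)(F)F | intermediate
18 | (1R,6S,7R)-cyclobutaniminium triflate (C8=N+ of the dimethylpyrrolidine; otherwise as 19) | COC(=O)C2=C(OS(=O)(=O)C(F)(F)F)CC[C@H]1[C@@H](CCC)C(=[N+]3[C@@H](C)CC[C@@H]3C)[C@@H]21.[O-]S(=O)(=O)C(F)(F)F | intermediate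
19 | methyl (1R,6S,7R)-8-oxo-7-propyl-3-(trifluoromethylsulfonyloxy)bicyclo[4.2.0]oct-2-ene-2-carboxylate (cis-fused; H1, H6 and H7 cis; propyl endo) | COC(=O)C2=C(OS(=O)(=O)C(F)(F)F)CC[C@H]1[C@@H](CCC)C(=O)[C@@H]21 | intermediate
20 | methyl 2-iodobenzoate | COC(=O)c1ccccc1I | starting material
21 | [2-(methoxycarbonyl)phenyl]magnesium chloride (LiCl complex) | COC(=O)c1ccccc1[Mg]Cl | intermediate
22 | chloromagnesium (1R,6S,7R,8R)-alkoxide: 19 with C8 bearing OMgCl (propyl face) and 2-(methoxycarbonyl)phenyl (H1/H7 face) | COC(=O)C2=C(OS(=O)(=O)C(F)(F)F)CC[C@H]1[C@@H](CCC)[C@](O[Mg]Cl)(c3ccccc3C(=O)OC)[C@@H]21 | intermediate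
23 | methyl (1R,6S,7R,8R)-3'-oxo-7-propyl-3-(trifluoromethylsulfonyloxy)-3'H-spiro[bicyclo[4.2.0]oct-2-ene-8,1'-[2]benzofuran]-2-carboxylate | COC(=O)C2=C(OS(=O)(=O)C(F)(F)F)CC[C@H]1[C@@H](CCC)[C@@]3(OC(=O)c4ccccc43)[C@@H]21 | intermediate
24 | pent-1-yne | C#CCCC | starting material
25 | methyl (1R,6S,7R,8R)-3'-oxo-3-(pent-1-yn-1-yl)-7-propyl-3'H-spiro[bicyclo[4.2.0]oct-2-ene-8,1'-[2]benzofuran]-2-carboxylate | COC(=O)C2=C(C#CCCC)CC[C@H]1[C@@H](CCC)[C@@]3(OC(=O)c4ccccc43)[C@@H]21 | intermediate
26 | dilithium (1R,6S,7R,8R)-8-(2-carboxylatophenyl)-8-hydroxy-3-(pent-1-yn-1-yl)-7-propylbicyclo[4.2.0]oct-2-ene-2-carboxylate | [Li+].[Li+].[O-]C(=O)C2=C(C#CCCC)CC[C@H]1[C@@H](CCC)[C@](O)(c3ccccc3C(=O)[O-])[C@@H]21 | intermediate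
27 | (1R,6S,7R,8R)-3'-oxo-3-(pent-1-yn-1-yl)-7-propyl-3'H-spiro[bicyclo[4.2.0]oct-2-ene-8,1'-[2]benzofuran]-2-carboxylic acid | OC(=O)C2=C(C#CCCC)CC[C@H]1[C@@H](CCC)[C@@]3(OC(=O)c4ccccc43)[C@@H]21 | intermediate
28 | CNP0248594.2: core of 27 with the C2 carboxyl closed onto the proximal alkyne carbon as a 5-[(Z)-butylidene]furan-2(5H)-one fused at C2–C3; (1R,6S,7R,8R), propyl endo, phthalide aryl carbon on the H1/H7 face | CCC/C=C1\OC(=O)C2=C1CC[C@H]1[C@@H](CCC)[C@@]3(OC(=O)c4ccccc43)[C@@H]21 | target

**Step count**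

Total: 10 steps. Longest linear sequence: 9 steps (1, 2, 4, 5, 6, 7, 8, 9, 10, from butanal); step 3 is a one-step side branch.

**Steps most likely to fail**

1. Step 6 (proposed new method). The keteniminium carbon may be captured by the neighbouring ester carbonyl (five-membered oxonium, then loss of the methyl group). The vinylketeniminium may undergo 4π-closure. A stepwise cation or enamine formation may erode the alkene geometry or epimerise C7, and the auxiliary may give poor facial selectivity.
Fallback with known chemistry, from 13 back to 19: the cycloaddition is run on a saturated four-atom tether, the established substrate class for bicyclo[4.2.0]octan-8-ones. NaBH4 (MeOH, 0 °C) reduces the ketone of 13 to methyl (6Z)-2-{2-[(2S,5S)-2,5-dimethylpyrrolidin-1-yl]-2-oxoethyl}-3-hydroxydec-6-enoate F1 (diastereomer mixture, harmless because C2 and C3 become sp2 again). TBSOTf and 2,6-lutidine give its tert-butyldimethylsilyl ether F2. Tf2O and 2,6-di-tert-butyl-4-methylpyridine in (CH2Cl)2 then lead through the O-triflyliminium triflate F3 and the keteniminium triflate F4 to the cyclobutaniminium triflate F5, and aq. NaHCO3 releases methyl (1R,6S,7R)-3-(tert-butyldimethylsilyloxy)-8-oxo-7-propylbicyclo[4.2.0]octane-2-carboxylate F6. HF·pyridine gives the hydroxy ketone methyl (1R,6S,7R)-3-hydroxy-8-oxo-7-propylbicyclo[4.2.0]octane-2-carboxylate F7. Dess–Martin periodinane gives the β-keto ester methyl (1R,6S,7R)-3,8-dioxo-7-propylbicyclo[4.2.0]octane-2-carboxylate F8. Tf2O and iPr2NEt (CH2Cl2, −78 °C) convert its ring enol into enol triflate 19.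

2. Step 7. The arylmagnesium may attack the β-triflyloxy enoate (addition–elimination at C3 or attack at sulfur) instead of the ketone, or deprotonate the cyclobutanone, which would also epimerise C7.
Fallback, from 19 back to 25: the triflate is removed before the organometallic step. Sonogashira coupling of 19 with 24 (Pd(PPh3)2Cl2, CuI, Et3N, THF, rt) gives methyl (1R,6S,7R)-8-oxo-3-(pent-1-yn-1-yl)-7-propylbicyclo[4.2.0]oct-2-ene-2-carboxylate F9. Addition of 21 in the presence of LaCl3·2LiCl (THF, −78 °C) gives the chloromagnesium alkoxide F10, which lactonises on warming to 25.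

3. Step 10. The carboxylate may attack the distal alkyne carbon (6-endo-dig, giving the 2-pyranone), or the exocyclic alkene geometry may erode.
Fallback, from 27 to 28: electrophile-induced cyclisation followed by reduction. I2 and NaHCO3 in MeCN give by anti iodolactonisation the (E)-1-iodobutylidene butenolide F11 (propyl cis to the ring oxygen). Pd(PPh3)4 and Bu3SnH (THF, rt) replace iodine by hydrogen with retention to give 28.

**Further compounds**

F1 | step 6 | methyl (6Z)-2-{2-[(2S,5S)-2,5-dimethylpyrrolidin-1-yl]-2-oxoethyl}-3-hydroxydec-6-enoate | CCC/C=C\CCC(O)C(CC(=O)N1[C@@H](C)CC[C@@H]1C)C(=O)OC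
F2 | step 6 | methyl (6Z)-3-(tert-butyldimethylsilyloxy)-2-{2-[(2S,5S)-2,5-dimethylpyrrolidin-1-yl]-2-oxoethyl}dec-6-enoate | CCC/C=C\CCC(O[Si](C)(C)C(C)(C)C)C(CC(=O)N1[C@@H](C)CC[C@@H]1C)C(=O)OC
F3 | step 6 | O-triflyliminium triflate of F2 | CCC/C=C\CCC(O[Si](C)(C)C(C)(C)C)C(CC(OS(=O)(=O)C(F)(F)F)=[N+]1[C@@H](C)CC[C@@H]1C)C(=O)OC.[O-]S(=O)(=O)C(F)(F)F
F4 | step 6 | keteniminium triflate from F2 | CCC/C=C\CCC(O[Si](C)(C)C(C)(C)C)C(C=C=[N+]1[C@@H](C)CC[C@@H]1C)C(=O)OC.[O-]S(=O)(=O)C(F)(F)F
F5 | step 6 | (1R,6S,7R)-cyclobutaniminium triflate of the saturated series | COC(=O)C2C(O[Si](C)(C)C(C)(C)C)CC[C@H]1[C@@H](CCC)C(=[N+]3[C@@H](C)CC[C@@H]3C)[C@@H]21.[O-]S(=O)(=O)C(F)(F)F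
F6 | step 6 | methyl (1R,6S,7R)-3-(tert-butyldimethylsilyloxy)-8-oxo-7-propylbicyclo[4.2.0]octane-2-carboxylate | COC(=O)C2C(O[Si](C)(C)C(C)(C)C)CC[C@H]1[C@@H](CCC)C(=O)[C@@H]21
F7 | step 6 | methyl (1R,6S,7R)-3-hydroxy-8-oxo-7-propylbicyclo[4.2.0]octane-2-carboxylate | COC(=O)C2C(O)CC[C@H]1[C@@H](CCC)C(=O)[C@@H]21
F8 | step 6 | methyl (1R,6S,7R)-3,8-dioxo-7-propylbicyclo[4.2.0]octane-2-carboxylate | COC(=O)C2C(=O)CC[C@H]1[C@@H](CCC)C(=O)[C@@H]21
F9 | step 7 | methyl (1R,6S,7R)-8-oxo-3-(pent-1-yn-1-yl)-7-propylbicyclo[4.2.0]oct-2-ene-2-carboxylate | COC(=O)C2=C(C#CCCC)CC[C@H]1[C@@H](CCC)C(=O)[C@@H]21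
F10 | step 7 | chloromagnesium (1R,6S,7R,8R)-alkoxide from F9 and 21 | COC(=O)C2=C(C#CCCC)CC[C@H]1[C@@H](CCC)[C@](O[Mg]Cl)(c3ccccc3C(=O)OC)[C@@H]21
F11 | step 10 | (E)-1-iodobutylidene analogue of 28 | CCC/C(I)=C1\OC(=O)C2=C1CC[C@H]1[C@@H](CCC)[C@@]3(OC(=O)c4ccccc43)[C@@H]21
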